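## Structural features

Hypothamnolic acid 18 is a meta-depside: two benzene rings joined only by an aryl ester between the C1 carboxyl of ring A and the C5' oxygen of ring B. Ring A is a pentasubstituted isophthalic acid unit (C1 ester carbonyl, C2 OH, C3 CO2H, C4 OMe, C5 H, C6 CH3). Ring B is hexasubstituted (C1' CO2H, C2' OH, C3' CH3, C4' OH, C5' O-acyl, C6' CH3). The molecule has no stereocentre, so no stereocentres stand next to each other; every problem is one of regiochemistry and chemoselectivity. The fragile groups are the aryl ester, which sits next to the free C4' hydroxyl and can shift to O4' or hydrolyse in base, the two ortho-hydroxy carboxylic acids, which decarboxylate in hot acid or base, and the trioxygenated ring B, which oxidizes easily once its phenols are free. The real difficulty lies in ring A: its two carboxyls and two phenolic oxygens must each be told apart (C1 esterified and C3 free, O4 methylated and O2 free), and the ester must join a 2,6-disubstituted acid to a 2,6-disubstituted phenol. The key step exploits the alternating pattern of ring A: C1 with its carboxyl, C6 with its methyl, C5 and C4 form a 3-methylglutaconate chain, and C2 together with C3 and its carboxyl form a malonyl unit. The two carboxyls therefore come from different building blocks and carry different ester groups from the moment the ring exists.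

## Logic of the disconnections

18 to 17. The four O–benzyl bonds are cut last (benzyl esters at C3 and C1', benzyl ethers at O2' and O4'). Neutral hydrogenolysis then releases all sensitive functions of 18 together, and every earlier step runs on a masked ring B. The demand is that every protecting group left in 17 be benzyl, so ring B must carry a benzyl ester and not the methyl ester of 10.

17 to 9 and 16. The depside C(=O)–O5' bond is cut, the only bond between the rings, which gives two halves of similar size. The forward step must esterify a doubly ortho-substituted acid with a doubly ortho-substituted phenol, so 9 may have only one free carboxyl and 16 only one free hydroxyl. The C2 hydroxyl of 9 is left unprotected: it is the hydroxyl that is free in 18, and it lies between two carbonyl groups and is a poor nucleophile.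

9 to 8 to 7. The O–allyl bond of the C1 ester and the O4–CH3 bond are cut in turn. This leads back to 7, in which the two carboxyls already differ as allyl and benzyl esters. The forward steps must remove allyl without touching benzyl, and must methylate O4 and not O2.

7 to 3 and 5, through 6. The ring bonds C1–C2 and C3–C4 are cut. Both ring oxygens become carbonyl oxygens of acyclic precursors, and a pentasubstituted arene is traded for a symmetric five-carbon diester and a three-carbon acid chloride. The forward step must acylate and cyclize through carbon, must reach the Z enoate, and must not scramble the ester groups. The anion of 3 has its ester carbonyls in a 1,5 relationship and cannot itself be a six-membered magnesium chelate; the chelate appears only in 6.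

3 to 1 and 2; 5 to 4. Only ester C–O bonds and the acyl C–Cl bond are cut. Both ester groups of 3 must be allyl, so that the alkoxide expelled on ring closure is the same as the one retained at C1; the forward exchange therefore consumes two molecules of 2 for each molecule of 1.

16 to 15 to 12 to 11 to 10. The benzyl ester O–C bond, the C5'–O bond (traced back to a formyl carbon through aryl migration), the two benzyl ether bonds and the C5'–CHO bond are cut. 10 already holds five of the six substituents, and its single free CH is the site of the missing oxygen. A formyl group serves as a latent hydroxyl that stays distinct from the two native phenols. The forward steps must formylate a flanked position, oxidize with aryl migration, and exchange a hindered methyl ester for a benzyl ester.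

## Other disconnections considered

Alternative 1: Ring B is cut at C1'–C6' and C3'–C4' and is built on a depside ester that already exists. In the forward step the enolate of benzyl 3-oxopentanoate A2 adds to the enol ester acceptor methyl (Z)-2-(aroyloxy)but-2-enoate A1, which carries the protected ring A acyl group. The ethyl ketone carbon then closes onto the methyl ester to give the cyclohexane-1,3-dione A3, which must be dehydrogenated to the arene.
- In its favour: the depside C–O bond is made early, by O-acylation of an unhindered enolate. On this point it is better than the chosen plan, which must join two hindered partners. All six ring B substituents are placed by construction.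
- Against it: A3 is one oxidation level below the arene, so an extra dehydrogenation is needed. The acyloxy group in A3 sits next to a ketone, so under the basic closure it can migrate to the neighbouring enolate oxygen or be cleaved by the liberated methoxide. The Dieckmann step needs the less acidic ketone position as nucleophile.
- Comparison: mechanistically it is sound but has more branch points. Ring A must still be made, with an extra O2 benzyl ether, so it offers no gain in step count.

Alternative 2: Ring B is cut at C1'–C2' and traced to a four-membered ring. The β-metallated ester derived from benzyl (E)-3-iodobut-2-enoate A5 adds to the squarate-derived dione 3-(benzyloxy)-4-methylcyclobut-3-ene-1,2-dione A4. Thermolysis of the resulting cyclobutenone A6 opens it to a dienylketene, which closes by 6π electrocyclization and tautomerizes to the hydroquinone A7.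
- In its favour: regiochemistry is fixed by construction, and the cascade is neutral and unimolecular. A7 emerges with the protection the depside needs (O4' benzylated, O5' free, O2' tied up by its hydrogen bond, benzyl ester in place). Here it is better than the chosen ring B sequence, which needs an ester exchange.
- Against it: a vinyl metal bearing an ester must be made and used at low temperature and must keep the E geometry, or the adduct lactonizes. A4 needs its own preparation. A7 is an air-sensitive hydroquinone.
- Comparison: the step count for ring B is about equal. It is the better plan on regiocontrol and protecting groups, and the weaker one on operational robustness. It leaves the ring A problem untouched and could be combined with the chosen key step, not substituted for it.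

Alternative 3: Ring A is cut at C1–C6 and is made last by a biomimetic aldol. Acid unmasks the methyl ketone of the ring B aryl ester A8 (a ketal-protected 3,5,7-trioxooctanoate with a benzyl ester at C4). The C2 methylene adds to C7, and dehydration and enolization give A9.
- In its favour: the depside ester is present before ring A exists, so there is no hindered esterification and no orthogonal ester at C1. On both points it is better than the chosen plan.
- Against it: A8 is an activated aryl ester of a polyketo acid. Claisen closure or pyranone formation onto C1 would expel the ring B phenoxide and destroy the depside link. The central carbon between two ketones invites retro-Claisen cleavage, and assembling A8 takes several steps through sensitive intermediates.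
- Comparison: A9 needs the same O4 over O2 methylation as 7, so on that point the plans are equal. Overall it is longer and its selectivity is harder to control than a cyclization whose only six-membered modes lead to, or funnel into, the arene.

Key step: step 3

Assumption: 1 is used as its commercial E and Z mixture and the alkene geometry is not controlled, since it equilibrates through the anion before ring closure. Ring A is numbered C1 (depside carbonyl) to C6 (methyl), and ring B C1' (carboxyl carbon) to C6'.

## Route

Step 1
Reactants: 1 dimethyl 3-methylpent-2-enedioate (dimethyl 3-methylglutaconate, E and Z mixture); 2 allyl alcohol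
Product: 3 diallyl 3-methylpent-2-enedioate (E and Z mixture)
Conditions: 2 (large excess, as solvent), Ti(OiPr)4 (5 mol %), reflux, MeOH distilled off
Reagents that add atoms: allyl alcohol (second equivalent of 2), C=CCO
Why: Titanium alkoxide catalysed transesterification of both ester groups, each taking up one molecule of 2 and releasing one molecule of methanol, driven to the diallyl ester by the excess of 2 and removal of methanol. The neutral Lewis acid avoids base-induced self-condensation of the glutaconate, and the alkene geometry is immaterial.

Step 2
Reactants: 4 monobenzyl malonate (3-(benzyloxy)-3-oxopropanoic acid)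
Product: 5 benzyl 3-chloro-3-oxopropanoate
Conditions: (COCl)2 (1.2 equiv), DMF (cat.), CH2Cl2, 0 °C to rt; evaporated and used at once
Reagents that add atoms: oxalyl chloride, O=C(Cl)C(=O)Cl
Why: Acid chloride formation through the Vilsmeier-type chloroiminium catalyst under neutral conditions; the benzyl ester is untouched, and immediate use avoids loss of HCl to the ketene on storage.

Step 3
Reactants: 3 diallyl 3-methylpent-2-enedioate (1.2 equiv); 5 benzyl 3-chloro-3-oxopropanoate
Product: 7 1-allyl 3-benzyl 2,4-dihydroxy-6-methylbenzene-1,3-dicarboxylate, via acylglutaconate triester 6 (not isolated)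
Conditions: MgCl2 (2.2 equiv), Et3N (3.5 equiv), MeCN, 0 °C; 5 added slowly, 0 °C to rt; then DBU (2.5 equiv), 50 °C; 1 M HCl work-up
Reagents that add atoms: none
Why: MgCl2 binds an ester carbonyl of 3 and Et3N removes the adjacent proton (soft enolization, single-point activation), and the carbon terminus of the symmetric anion is acylated by 5 to give 6, which is at once deprotonated and held as the six-membered magnesium chelate of a β-keto ester; either terminus gives the same triester. Any (benzyloxycarbonyl)ketene formed from 5 and the amine is captured at its central carbon by the same nucleophile and converges on 6. DBU then generates the enolate at the malonyl methylene (the future C3), the extended anion of 6 equilibrates the enoate geometry, and the Z form closes by 6-exo-trig attack of C3 on the distal conjugated allyl ester (Dieckmann, or intramolecular Claisen, condensation); loss of allyloxide and two enolizations give the resorcinol, which makes the closure irreversible. The closest known reaction types are the magnesium-mediated C-acylation of active-methylene esters with acid chlorides and the base-induced Claisen aromatization of 2-acylglutaconates, and of the isomeric 2-pyranones, to resorcylates. No stereocentre is formed, since every transient sp3 carbon is lost on aromatization. The step needs C- over O-acylation and C- over O-cyclization: the magnesium ion ties up the enolate oxygens and leaves carbon as the nucleophilic site, and a pyranone formed by O-closure is reopened by the liberated allyloxide and drains to the arene. Only the distal ester can be reached through a six-membered transition state, and the expelled allyloxide matches the ester retained at C1, so exchange there is degenerate and the allyl and benzyl esters at C1 and C3 stay distinct.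

Step 4
Reactants: 7 1-allyl 3-benzyl 2,4-dihydroxy-6-methylbenzene-1,3-dicarboxylate
Product: 8 1-allyl 3-benzyl 2-hydroxy-4-methoxy-6-methylbenzene-1,3-dicarboxylate
Conditions: MeI (1.1 equiv), K2CO3 (1.2 equiv), acetone, rt
Reagents that add atoms: iodomethane, CI
Why: Williamson ether synthesis; O4 has an open ortho position (C5–H) whereas O2 lies between two ester carbonyls, is doubly chelated and shielded, so monoalkylation should occur at O4.

Step 5
Reactants: 8 1-allyl 3-benzyl 2-hydroxy-4-methoxy-6-methylbenzene-1,3-dicarboxylate
Product: 9 3-[(benzyloxy)carbonyl]-2-hydroxy-4-methoxy-6-methylbenzoic acid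
Conditions: Pd(PPh3)4 (3 mol %), morpholine (3 equiv), THF, rt; then 1 M HCl
Reagents that add atoms: none
Why: Tsuji–Trost deallylation; zerovalent palladium ionizes only the allyl ester to a π-allyl complex that morpholine captures, and the benzyl ester, methyl ether and phenol are inert.

Step 6
Reactants: 10 atraric acid (methyl 2,4-dihydroxy-3,6-dimethylbenzoate)
Product: 11 methyl 5-formyl-2,4-dihydroxy-3,6-dimethylbenzoate
Conditions: Cl2CHOMe (1.5 equiv), TiCl4 (3 equiv), CH2Cl2, 0 °C to rt; then ice and 1 M HCl
Reagents that add atoms: dichloromethyl methyl ether, COC(Cl)Cl; water, O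
Why: Rieche formylation; C5 is the only free ring position, ortho to O4 (delivery through the titanium phenoxide) and para to O2, and hydrolysis of the α-chloro ether on work-up gives the aldehyde.

Step 7
Reactants: 11 methyl 5-formyl-2,4-dihydroxy-3,6-dimethylbenzoate
Product: 12 methyl 2,4-bis(benzyloxy)-5-formyl-3,6-dimethylbenzoate
Conditions: BnBr (2.5 equiv), K2CO3 (3 equiv), DMF, 60 °C
Reagents that add atoms: benzyl bromide (first equivalent), BrCc1ccccc1; benzyl bromide (second equivalent), BrCc1ccccc1
Why: Twofold Williamson ether synthesis, one molecule of benzyl bromide for each phenol; both chelated phenols are alkylated under forcing polar aprotic conditions, and the aldehyde and ester have no other reactive site.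

Step 8
Reactants: 12 methyl 2,4-bis(benzyloxy)-5-formyl-3,6-dimethylbenzoate
Product: 15 2,4-bis(benzyloxy)-5-hydroxy-3,6-dimethylbenzoic acid, via aryl formate 13 (not isolated), via hydroxy methyl ester 14 (not isolated)
Conditions: mCPBA (1.3 equiv), CH2Cl2, 0 °C to rt; solvent exchanged for DMSO–H2O, KOH (6 equiv), 70 °C, argon; then 1 M HCl, 0 °C
Reagents that add atoms: 3-chloroperoxybenzoic acid, O=C(OO)c1cccc(Cl)c1; potassium hydroxide, [K+].[OH-]
Why: Baeyer–Villiger (Dakin-type) oxidation, in which the electron-rich aryl group with ortho and para alkoxy substituents migrates in preference to hydride; hydroxide then cleaves the formate at once and the hindered methyl ester more slowly, as poorly solvated hydroxide in DMSO does with doubly ortho-substituted benzoates.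

Step 9
Reactants: 15 2,4-bis(benzyloxy)-5-hydroxy-3,6-dimethylbenzoic acid
Product: 16 benzyl 2,4-bis(benzyloxy)-5-hydroxy-3,6-dimethylbenzoate
Conditions: BnBr (1.05 equiv), KHCO3 (1.2 equiv), DMF, rt
Reagents that add atoms: benzyl bromide, BrCc1ccccc1
Why: Carboxylate O-alkylation, which takes place at the benzylic carbon and is insensitive to hindrance at the carboxyl; KHCO3 does not ionize the flanked phenol, so O5' stays free.

Step 10
Reactants: 9 3-[(benzyloxy)carbonyl]-2-hydroxy-4-methoxy-6-methylbenzoic acid; 16 benzyl 2,4-bis(benzyloxy)-5-hydroxy-3,6-dimethylbenzoate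
Product: 17 benzyl 2,4-bis(benzyloxy)-5-({3-[(benzyloxy)carbonyl]-2-hydroxy-4-methoxy-6-methylbenzoyl}oxy)-3,6-dimethylbenzoate
Conditions: (CF3CO)2O (3 equiv), toluene, 0 °C to rt (9 activated first, then 16 added)
Reagents that add atoms: none
Why: Esterification through the mixed trifluoroacetic anhydride, the standard depside coupling; the electron-rich acid ionizes towards an acylium-like species that is little affected by ortho hindrance and is captured by the only free hydroxyl of 16, while O2 of 9 is too deactivated to compete.

Step 11
Reactants: 17 benzyl 2,4-bis(benzyloxy)-5-({3-[(benzyloxy)carbonyl]-2-hydroxy-4-methoxy-6-methylbenzoyl}oxy)-3,6-dimethylbenzoate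
Product: 18 hypothamnolic acid
Conditions: H2 (1 atm), 10% Pd/C, EtOAc, rt
Reagents that add atoms: none
Why: Catalytic hydrogenolysis of two benzyl esters and two benzyl ethers under neutral conditions, which spares the aryl ester and avoids acyl shift to O4' and decarboxylation.

## Compound list

1 | dimethyl 3-methylpent-2-enedioate (dimethyl 3-methylglutaconate, E and Z mixture) | COC(=O)CC(C)=CC(=O)OC | starting material
2 | allyl alcohol (prop-2-en-1-ol) | C=CCO | starting material
3 | diallyl 3-methylpent-2-enedioate (E and Z mixture; the Z isomer is written) | C=CCOC(=O)C/C(C)=C\C(=O)OCC=C | intermediate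
4 | monobenzyl malonate (3-(benzyloxy)-3-oxopropanoic acid) | O=C(O)CC(=O)OCc1ccccc1 | starting material
5 | benzyl 3-chloro-3-oxopropanoate | O=C(Cl)CC(=O)OCc1ccccc1 | intermediate
6 | diallyl 4-[3-(benzyloxy)-3-oxopropanoyl]-3-methylpent-2-enedioate (racemic, enolizable, E and Z mixture) | C=CCOC(=O)C=C(C)C(C(=O)CC(=O)OCc1ccccc1)C(=O)OCC=C | intermediate
7 | 1-allyl 3-benzyl 2,4-dihydroxy-6-methylbenzene-1,3-dicarboxylate | C=CCOC(=O)c1c(C)cc(O)c(C(=O)OCc2ccccc2)c1O | intermediate
8 | 1-allyl 3-benzyl 2-hydroxy-4-methoxy-6-methylbenzene-1,3-dicarboxylate | C=CCOC(=O)c1c(C)cc(OC)c(C(=O)OCc2ccccc2)c1O | intermediate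
9 | 3-[(benzyloxy)carbonyl]-2-hydroxy-4-methoxy-6-methylbenzoic acid | COc1cc(C)c(C(=O)O)c(O)c1C(=O)OCc1ccccc1 | intermediate
10 | atraric acid (methyl 2,4-dihydroxy-3,6-dimethylbenzoate) | COC(=O)c1c(C)cc(O)c(C)c1O | starting material
11 | methyl 5-formyl-2,4-dihydroxy-3,6-dimethylbenzoate | COC(=O)c1c(C)c(C=O)c(O)c(C)c1O | intermediate
12 | methyl 2,4-bis(benzyloxy)-5-formyl-3,6-dimethylbenzoate | COC(=O)c1c(C)c(C=O)c(OCc2ccccc2)c(C)c1OCc1ccccc1 | intermediate
13 | methyl 2,4-bis(benzyloxy)-5-(formyloxy)-3,6-dimethylbenzoate | COC(=O)c1c(C)c(OC=O)c(OCc2ccccc2)c(C)c1OCc1ccccc1 | intermediate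
14 | methyl 2,4-bis(benzyloxy)-5-hydroxy-3,6-dimethylbenzoate | COC(=O)c1c(C)c(O)c(OCc2ccccc2)c(C)c1OCc1ccccc1 | intermediate
15 | 2,4-bis(benzyloxy)-5-hydroxy-3,6-dimethylbenzoic acid | Cc1c(O)c(OCc2ccccc2)c(C)c(OCc2ccccc2)c1C(=O)O | intermediate
16 | benzyl 2,4-bis(benzyloxy)-5-hydroxy-3,6-dimethylbenzoate | Cc1c(O)c(OCc2ccccc2)c(C)c(OCc2ccccc2)c1C(=O)OCc1ccccc1 | intermediate
17 | benzyl 2,4-bis(benzyloxy)-5-({3-[(benzyloxy)carbonyl]-2-hydroxy-4-methoxy-6-methylbenzoyl}oxy)-3,6-dimethylbenzoate | COc1cc(C)c(C(=O)Oc2c(C)c(C(=O)OCc3ccccc3)c(OCc3ccccc3)c(C)c2OCc2ccccc2)c(O)c1C(=O)OCc1ccccc1 | intermediate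
18 | hypothamnolic acid | COc1cc(C)c(C(=O)Oc2c(C)c(C(=O)O)c(O)c(C)c2O)c(O)c1C(=O)O | target

## Step count and least certain steps

Total step count: 11. Longest linear sequence: 6 steps (10 to 11 to 12 to 15 to 16 to 17 to 18; the sequence 1 to 3 to 7 to 8 to 9 to 17 to 18 is equally long).

Step 3 (key step). The most likely failures are diversion of 5 into ketene oligomers before the weakly activated anion of 3 can capture it, and ring closure of 6 through the enol oxygen instead of through C3. Partial exchange of the benzyl ester by liberated allyloxide would also erode the C1 and C3 differentiation. The fallback sets out from 3 and 5 and returns at 7, and it accepts the O-closure on purpose. The sodium enolate of 3 (NaH, THF, 0 °C) is acylated with 5 and the crude 6 is warmed with acid (TsOH, toluene). This should give the 2-pyranone allyl 6-[2-(benzyloxy)-2-oxoethyl]-4-methyl-2-oxo-2H-pyran-5-carboxylate F1, the known fate of 2-acyl-3-methylglutaconates, and F1 is isolated. F1 is then treated with Mg(OCH2CH=CH2)2 (2 equiv) in THF at 60 °C. Allyloxide reopens the lactone to the magnesium enolate of 6 with the allyl ester restored, and closure through carbon gives 7, as in the known alkoxide-induced rearrangement of 6-(alkoxycarbonylmethyl)-2-pyranones to resorcylates.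

Step 4. The risk is loss of site selectivity: methylation at O2 or at both oxygens, since both phenols are chelated and of similar acidity. The fallback sets out from 7 and returns at 17, and it fixes the site by tethering. Deallylation of 7 (Pd(PPh3)4, morpholine) gives 3-[(benzyloxy)carbonyl]-2,4-dihydroxy-6-methylbenzoic acid F2. Acetone with (CF3CO)2O and CF3CO2H ties the C1 carboxyl and O2 together as benzyl 7-hydroxy-2,2,5-trimethyl-4-oxo-4H-1,3-benzodioxine-8-carboxylate F3, in which O4 is the only free hydroxyl. MeI and K2CO3 give benzyl 7-methoxy-2,2,5-trimethyl-4-oxo-4H-1,3-benzodioxine-8-carboxylate F4. The sodium phenoxide of 16 (NaH, THF, 60 °C) then opens the dioxinone, the known alkoxide opening of salicylate acetonides, with loss of acetone, and gives 17 with O2 free.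

Step 8. The risks are incomplete saponification of the doubly ortho-substituted methyl ester and oxidative degradation of the electron-rich phenoxide during the prolonged hot alkaline treatment. Hydride migration in the peracid step would be a lesser concern. The fallback sets out from 13, taken crude from the peracid oxidation, and returns at 16. Formate 13 is cleaved with K2CO3 in MeOH at 0 °C so that 14 is isolated. The phenol is masked with MOMCl and iPr2NEt as methyl 2,4-bis(benzyloxy)-5-(methoxymethoxy)-3,6-dimethylbenzoate F5. Saponification (KOH, DMSO–H2O, 80 °C), now without a phenoxide, gives 2,4-bis(benzyloxy)-5-(methoxymethoxy)-3,6-dimethylbenzoic acid F6. BnBr and K2CO3 give benzyl 2,4-bis(benzyloxy)-5-(methoxymethoxy)-3,6-dimethylbenzoate F7, and HCl in MeOH removes the acetal to give 16.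

Step 10. The risks are slow acylation because both partners are doubly ortho-substituted, trifluoroacetylation of the phenol of 16 that diverts the nucleophile, and self-condensation of 9 through its free O2. The fallback sets out from 8 and returns at 18, with O2 protected and the acid chloride coupled to the phenoxide. BnBr and Cs2CO3 in DMF at 60 °C give 1-allyl 3-benzyl 2-(benzyloxy)-4-methoxy-6-methylbenzene-1,3-dicarboxylate F8. Pd(PPh3)4 and morpholine give 2-(benzyloxy)-3-[(benzyloxy)carbonyl]-4-methoxy-6-methylbenzoic acid F9. (COCl)2 with catalytic DMF gives benzyl 2-(benzyloxy)-3-(chlorocarbonyl)-6-methoxy-4-methylbenzoate F10. The sodium phenoxide of 16 (NaH, THF, 0 °C to reflux) gives benzyl 2,4-bis(benzyloxy)-5-({2-(benzyloxy)-3-[(benzyloxy)carbonyl]-4-methoxy-6-methylbenzoyl}oxy)-3,6-dimethylbenzoate F11. Hydrogenolysis (H2, 10% Pd/C, EtOAc) of all five benzyl groups then gives 18.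

## Further compounds

F1 | step 3 | allyl 6-[2-(benzyloxy)-2-oxoethyl]-4-methyl-2-oxo-2H-pyran-5-carboxylate | O=C1C=C(C)C(C(=O)OCC=C)=C(CC(=O)OCc2ccccc2)O1
F2 | step 4 | 3-[(benzyloxy)carbonyl]-2,4-dihydroxy-6-methylbenzoic acid | Cc1cc(O)c(C(=O)OCc2ccccc2)c(O)c1C(=O)O
F3 | step 4 | benzyl 7-hydroxy-2,2,5-trimethyl-4-oxo-4H-1,3-benzodioxine-8-carboxylate | CC1(C)OC(=O)c2c(C)cc(O)c(C(=O)OCc3ccccc3)c2O1
F4 | step 4 | benzyl 7-methoxy-2,2,5-trimethyl-4-oxo-4H-1,3-benzodioxine-8-carboxylate | CC1(C)OC(=O)c2c(C)cc(OC)c(C(=O)OCc3ccccc3)c2O1
F5 | step 8 | methyl 2,4-bis(benzyloxy)-5-(methoxymethoxy)-3,6-dimethylbenzoate | COCOc1c(C)c(C(=O)OC)c(OCc2ccccc2)c(C)c1OCc1ccccc1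
F6 | step 8 | 2,4-bis(benzyloxy)-5-(methoxymethoxy)-3,6-dimethylbenzoic acid | COCOc1c(C)c(C(=O)O)c(OCc2ccccc2)c(C)c1OCc1ccccc1
F7 | step 8 | benzyl 2,4-bis(benzyloxy)-5-(methoxymethoxy)-3,6-dimethylbenzoate | COCOc1c(C)c(C(=O)OCc2ccccc2)c(OCc2ccccc2)c(C)c1OCc1ccccc1
F8 | step 10 | 1-allyl 3-benzyl 2-(benzyloxy)-4-methoxy-6-methylbenzene-1,3-dicarboxylate | C=CCOC(=O)c1c(C)cc(OC)c(C(=O)OCc2ccccc2)c1OCc1ccccc1
F9 | step 10 | 2-(benzyloxy)-3-[(benzyloxy)carbonyl]-4-methoxy-6-methylbenzoic acid | COc1cc(C)c(C(=O)O)c(OCc2ccccc2)c1C(=O)OCc1ccccc1
F10 | step 10 | benzyl 2-(benzyloxy)-3-(chlorocarbonyl)-6-methoxy-4-methylbenzoate | COc1cc(C)c(C(=O)Cl)c(OCc2ccccc2)c1C(=O)OCc1ccccc1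
F11 | step 10 | benzyl 2,4-bis(benzyloxy)-5-({2-(benzyloxy)-3-[(benzyloxy)carbonyl]-4-methoxy-6-methylbenzoyl}oxy)-3,6-dimethylbenzoate | COc1cc(C)c(C(=O)Oc2c(C)c(C(=O)OCc3ccccc3)c(OCc3ccccc3)c(C)c2OCc2ccccc2)c(OCc2ccccc2)c1C(=O)OCc1ccccc1
A1 | alternative 1 | methyl (Z)-2-({2-(benzyloxy)-3-[(benzyloxy)carbonyl]-4-methoxy-6-methylbenzoyl}oxy)but-2-enoate | C/C=C(\OC(=O)c1c(C)cc(OC)c(C(=O)OCc2ccccc2)c1OCc1ccccc1)C(=O)OC
A2 | alternative 1 | benzyl 3-oxopentanoate | CCC(=O)CC(=O)OCc1ccccc1
A3 | alternative 1 | benzyl 5-({2-(benzyloxy)-3-[(benzyloxy)carbonyl]-4-methoxy-6-methylbenzoyl}oxy)-3,6-dimethyl-2,4-dioxocyclohexane-1-carboxylate (mixture of stereoisomers and enol forms) | CC1C(OC(=O)c2c(C)cc(OC)c(C(=O)OCc3ccccc3)c2OCc2ccccc2)C(=O)C(C)C(=O)C1C(=O)OCc1ccccc1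
A4 | alternative 2 | 3-(benzyloxy)-4-methylcyclobut-3-ene-1,2-dione | CC1=C(OCc2ccccc2)C(=O)C1=O
A5 | alternative 2 | benzyl (E)-3-iodobut-2-enoate | C/C(I)=C\C(=O)OCc1ccccc1
A6 | alternative 2 | benzyl (E)-3-[2-(benzyloxy)-1-hydroxy-3-methyl-4-oxocyclobut-2-en-1-yl]but-2-enoate (racemic) | CC1=C(OCc2ccccc2)C(O)(/C(C)=C/C(=O)OCc2ccccc2)C1=O
A7 | alternative 2 | benzyl 4-(benzyloxy)-2,5-dihydroxy-3,6-dimethylbenzoate | Cc1c(O)c(OCc2ccccc2)c(C)c(O)c1C(=O)OCc1ccccc1
A8 | alternative 3 | benzyl 2,4-bis(benzyloxy)-5-({4-[(benzyloxy)carbonyl]-6-(2-methyl-1,3-dioxolan-2-yl)-3,5-dioxohexanoyl}oxy)-3,6-dimethylbenzoate (racemic, enolizable) | CC1(CC(=O)C(C(=O)OCc2ccccc2)C(=O)CC(=O)Oc2c(C)c(C(=O)OCc3ccccc3)c(OCc3ccccc3)c(C)c2OCc2ccccc2)OCCO1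
A9 | alternative 3 | benzyl 2,4-bis(benzyloxy)-5-({3-[(benzyloxy)carbonyl]-2,4-dihydroxy-6-methylbenzoyl}oxy)-3,6-dimethylbenzoate | Cc1cc(O)c(C(=O)OCc2ccccc2)c(O)c1C(=O)Oc1c(C)c(C(=O)OCc2ccccc2)c(OCc2ccccc2)c(C)c1OCc1ccccc1
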